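Over the 10 h of the run the flasks hold the same charges and differ in how these go in.

| setting | winter | noon | autumn | midnight |
|---|---|---|---|---|
| starting material | 10 mM | 10 mM (fed, over 4.0 h) | 10 mM | 10 mM |
| partner | 15.0 mM (fed, over 1.0 h) | 15.0 mM | 15.0 mM | 15.0 mM (fed, over 4.0 h) |
| second substrate | 10.0 mM | 10.0 mM | 10.0 mM | 10.0 mM |
| time | 10 h | 10 h | 10 h | 10 h |
| remark | all else is in the flask from the start; the feed brings no volume worth counting | all else is in the flask from the start; the feed brings no volume worth counting | everything together at the start | all else is in the flask from the start; the feed brings no volume worth counting |

    starting material + partner ⇌ target (K1 = 910 M⁻¹, k1 = 0.44 M⁻¹ min⁻¹)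
    second substrate + partner ⇌ second product (K2 = 9.0 M⁻¹, k2 = 0.016 M⁻¹ min⁻¹)
    partner → decomposed reagent (k3 = 7.8 × 10⁻⁴ min⁻¹)
    2 partner → self-condensation product (k4 = 0.29 M⁻¹ min⁻¹)

1. the flask that comes out highest in amount of target, in percent of the starting material charged, or "all alike" when all lie within 1.5 percentage points (winter / noon / autumn / midnight / all alike)
2. target at the end, in percent of the starting material charged, winter
3. target at the end, in percent of the starting material charged, noon
4. target at the end, in percent of the starting material charged, autumn
5. target at the end, in percent of the starting material charged, midnight

Follow one molecule of partner to its fork, with concentrations as charged. Toward target it leaves at 0.00440 min⁻¹ and toward self-condensation product at 0.00870 min⁻¹, two molecules going at each turn. The remaining steps take it at 9.40 × 10⁻⁴ min⁻¹, less than the way to target. The quotient of the first two, 1.98, is the waste ratio, a selectivity factor: partner used by self-condensation per partner used on target, proportional to [partner]/[starting material].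

The first half-life of partner by self-condensation is 1.92 h. The feed of winter, 1.0 h, is shorter than this, so winter should stay near autumn. In noon the same life is shorter than the 4.0 h feed of starting material, so the ratio starts above the autumn figure and noon should come last.

In midnight partner enters at 3.75 mM h⁻¹ and climbs until its losses equal the feed, near [partner] = 6.75 mM with starting material at its charge. The chance of reaching target is then 47.5%, which puts target at 71.3% of the starting material charged.

The weak link is that held [starting material]. Taken midway between its charge and what this yield leaves, it stands at 6.43 mM, the partner level rises to 7.63 mM, and the yield comes to 51.8%. The same step from that yield, with [starting material] at 7.41 mM and the partner level at 7.37 mM, gives 57.7%. The reckoning for midnight therefore stands near 54.8%. That figure is for a one-way step, and the omission is not negligible: the way back from target has a half-life of 23.9 h, so by that step alone target formed at the start would lose 25.2% of itself over the 10 h of the run.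

The forecast names midnight, with 50% for winter, 38% for noon, 48% for autumn and 61% for midnight, the last above the reckoning here, on the ground that “feeding partner slowly into the flask already holding starting material keeps its level low”.

The simulation puts midnight highest, with 51.4% in winter, 33.9% in noon, 49.8% in autumn and 54.5% in midnight.

In midnight at 4.00 h, the end of the feed, partner at 46.4% of its charge and starting material at 63.5% of its charge turn the waste ratio of 1.98 into 1.45. In noon the ratio, counted on the forward step, reads 6.8 at 0.860 h, higher than 1.98, and falls to 0.17 at 10.0 h, when self-condensation product stands at 4.42 mM in noon against 2.97 mM in midnight.

(The constants used here were drawn at random within sensible limits.)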